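## Retrosynthetic overview

- The acid comes from its methyl ester; the C3 hydroxyl left by the initiating epoxide is removed by radical deoxygenation, and the ring B olefin is moved into the C8=C9 position by acid equilibration after the cascade.
- Rings A and B come from an open-chain (S,S)-epoxy tetraenoate in one Lewis acid-triggered cationic cascade: ring A closes first (C4–C5, epoxide opening), then ring B (C9–C10).
- The open chain comes from a Wittig union, then diimide reduction, of (2R,3S)-epoxygeranial (from geraniol by asymmetric epoxidation) with the C12 ylide of methyl farnesoate; the two terpenes supply all 25 skeletal carbons.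
- Enabling feature: C4 of ring A, the quaternary stereocentre carrying methyl and 4-methylpent-3-enyl, is the tertiary epoxide carbon of epoxygeraniol. The (E)-olefins C5=C10 and C8=C9 lie 1,5 to it and to each other, so both rings fold chair–chair, and the conjugated C13=C14 enoate is too electron-poor to carry the cascade beyond ring B.

Key step: step 8

Remark on numbering: the decalin is numbered as in labdanes (ring A = C1–C5 and C10; ring B = C5–C10; side chain C11–C15 on C9; β = the face of the C10 methyl).

Assumption: geraniol and methyl (2E,6E)-farnesoate are purchased; the latter is otherwise one oxidation–esterification step from (2E,6E)-farnesol.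

## Route

Step 1
Reactants: 1 geraniol
Product: 2 (2S,3S)-2,3-epoxygeraniol
Conditions: Ti(OiPr)4 (5 mol%), L-(+)-diethyl tartrate (6 mol%), t-BuOOH (2 equiv), 4 Å MS, CH2Cl2, −20 °C
Reagents that add atoms: tert-butyl hydroperoxide, CC(C)(C)OO
Why: Katsuki–Sharpless asymmetric epoxidation; the titanium tartrate complex binds the allylic alcohol and delivers oxygen to one face of the 2,3-olefin only (the remote 6,7-olefin is not directed), the L-(+)-tartrate setting both epoxide centres as (2S,3S).

Step 2
Reactants: 2 (2S,3S)-2,3-epoxygeraniol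
Product: 3 (2R,3S)-3-methyl-3-(4-methylpent-3-en-1-yl)oxirane-2-carbaldehyde
Conditions: TEMPO (10 mol%), PhI(OAc)2 (1.1 equiv), CH2Cl2, 20 °C
Reagents that add atoms: none
Why: oxoammonium-mediated oxidation of the primary alcohol stops at the aldehyde under neutral conditions that leave the epoxide, its two stereocentres and the trisubstituted olefin untouched (the new descriptor at C2 reflects only a change of priorities).

Step 3
Reactants: 4 methyl (2E,6E)-farnesoate
Product: 5 methyl (2E,6E,10E)-12-hydroxy-3,7,11-trimethyldodeca-2,6,10-trienoate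
Conditions: SeO2 (10 mol%), t-BuOOH (3 equiv), salicylic acid (10 mol%), CH2Cl2, 0 → 20 °C, stopped at partial conversion
Reagents that add atoms: tert-butyl hydroperoxide, CC(C)(C)OO
Why: Riley allylic oxidation (ene reaction, then 2,3-sigmatropic shift) attacks the most electron-rich terminal trisubstituted olefin at its (E)-methyl group, the enoate olefin being deactivated, and returns the (E)-allylic alcohol.

Step 4
Reactants: 5 methyl (2E,6E,10E)-12-hydroxy-3,7,11-trimethyldodeca-2,6,10-trienoate
Product: 6 methyl (2E,6E,10E)-12-bromo-3,7,11-trimethyldodeca-2,6,10-trienoate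
Conditions: CBr4 (1.3 equiv), PPh3 (1.3 equiv), CH2Cl2, 0 °C
Reagents that add atoms: carbon tetrabromide, BrC(Br)(Br)Br
Why: Appel reaction; SN2 displacement of the alkoxyphosphonium group at the primary allylic carbon keeps the olefin geometry.

Step 5
Reactants: 6 methyl (2E,6E,10E)-12-bromo-3,7,11-trimethyldodeca-2,6,10-trienoate
Product: 7 [(2E,6E,10E)-12-methoxy-2,6,10-trimethyl-12-oxododeca-2,6,10-trien-1-yl]triphenylphosphonium bromide
Conditions: PPh3 (1.1 equiv), MeCN, 40 °C
Reagents that add atoms: triphenylphosphine, c1ccc(cc1)P(c1ccccc1)c1ccccc1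
Why: SN2 quaternisation of triphenylphosphine by the primary allylic bromide.

Step 6
Reactants: 7 phosphonium bromide; 3 epoxy aldehyde
Product: 9 methyl (2E,6E,10E)-3,7,11-trimethyl-13-[(2S,3S)-3-methyl-3-(4-methylpent-3-en-1-yl)oxiran-2-yl]trideca-2,6,10,12-tetraenoate (12E/12Z mixture), via phosphonium ylide 8 (not isolated)
Conditions: NaN(SiMe3)2 (1.0 equiv), THF, −78 °C; then 3, −78 → 0 °C
Reagents that add atoms: none
Why: Wittig olefination; the allylic ylide reacts through its α-carbon with the aldehyde at low temperature, where ester and epoxide are inert, and the E/Z mixture at the new 12,13-olefin is of no consequence because step 7 saturates it.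

Step 7
Reactants: 9 tetraenoate epoxide
Product: 10 methyl (2E,6E,10E)-3,7,11-trimethyl-13-[(2S,3S)-3-methyl-3-(4-methylpent-3-en-1-yl)oxiran-2-yl]trideca-2,6,10-trienoate
Conditions: 2-nitrobenzenesulfonylhydrazide (3 equiv), Et3N, CH2Cl2, 20 °C
Reagents that add atoms: none
Why: diimide, formed in the flask, transfers H2 in a concerted syn manner to the only 1,2-disubstituted olefin much faster than to the four trisubstituted ones, and as a neutral reductant it spares the epoxide that hydride or catalytic hydrogenation would endanger.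

Step 8
Reactants: 10 (S,S)-epoxy tetraenoate
Product: 13 3β-hydroxy 7-ene bicyclic ester (3β-OH; 4β-CH3; 4α-(4-methylpent-3-enyl); 5α-H; 9α-H; 10β-CH3; C7=C8 olefin; C9 bears (E)-CH2CH2C(CH3)=CHCO2CH3), via monocyclic C10 carbocation 11 (not isolated), via bicyclic C8 carbocation 12 (not isolated)
Conditions: MeAlCl2 (2.5 equiv), CH2Cl2, −94 → −78 °C; Et3N–MeOH quench, aq. NaHCO3
Reagents that add atoms: none
Why: MeAlCl2 coordinates the epoxide oxygen and the tertiary C4–O bond is opened with inversion by C5 of the C5=C10 olefin (ring A, 6-endo-trig at the olefin, the breaking C–O bond exocyclic to the new ring); the tertiary C10 cation 11 is then attacked by C9 of the C8=C9 olefin (ring B, 6-endo-trig), which forms the C9–C10 bond and the tertiary C8 cation 12, and loss of a proton ends the cascade. The closest known reaction type is the Lewis acid-promoted cyclization of epoxy polyenes (biomimetic cation–olefin polycyclization), long used for drimane- and labdane-type decalins. C3 keeps the configuration of the epoxide carbon (equatorial 3β-oxygen); C4 is set by anti opening of the (E)-trisubstituted epoxide, which puts the 4-methylpent-3-enyl group (trans to C2 in geraniol) equatorial and the methyl axial; C5 and C10 follow from anti addition across the (E)-C5=C10 olefin in a chair–chair array (trans ring fusion, H5 anti to the C10 methyl); C9 follows from anti addition across the (E)-C8=C9 olefin. The step needs opening at the tertiary rather than the secondary epoxide carbon (secured by substitution and by six-membered ring formation), no participation of the side-chain olefins (the isopropylidene group sits equatorial on C4 and cannot reach C10; the C13=C14 enoate is conjugated and Lewis acid-complexed, hence too electron-poor to attack C8) and a defined position of the new ring B olefin. The last point is not secured by the substrate: proton loss from C7 should dominate kinetically, with some loss from C17 and C9, so 13 is taken on together with its 8(17)-ene and 8-ene isomers, which step 9 converges.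

Step 9
Reactants: 13 3β-hydroxy 7-ene bicyclic ester (used with its 8(17)-ene and 8-ene isomers)
Product: 14 methyl (2E)-5-[(4aR,5S,6S,8aS)-6-hydroxy-2,5,8a-trimethyl-5-(4-methylpent-3-en-1-yl)-3,4,4a,5,6,7,8,8a-octahydronaphthalen-1-yl]-3-methylpent-2-enoate
Conditions: TsOH (10 mol%), benzene, 50 °C
Reagents that add atoms: none
Why: acid-catalysed double-bond migration; reversible protonation regenerates the tertiary C8 cation and thermodynamic control should favour the tetrasubstituted C8=C9 olefin over the 7-ene and the exocyclic 8(17)-ene (remaining isomers are removed on AgNO3-impregnated silica and recycled), while the isopropylidene group and the (E)-enoate already sit in their most stable positions.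

Step 10
Reactants: 14 3β-hydroxy 8-ene ester
Product: 15 O-(3β-yl) 1H-imidazole-1-carbothioate of 14
Conditions: 1,1'-thiocarbonyldiimidazole (2 equiv), DMAP (20 mol%), toluene, 90 °C
Reagents that add atoms: 1,1'-thiocarbonyldiimidazole, S=C(n1ccnc1)n1ccnc1
Why: thioacyl transfer to the equatorial secondary 3β-hydroxyl under non-basic conditions that do not touch the enoate or the olefins.

Step 11
Reactants: 15 imidazole-1-carbothioate
Product: 16 methyl (2E)-3-methyl-5-[(4aS,5S,8aS)-2,5,8a-trimethyl-5-(4-methylpent-3-en-1-yl)-3,4,4a,5,6,7,8,8a-octahydronaphthalen-1-yl]pent-2-enoate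
Conditions: Bu3SnH (3 equiv), PhSeSePh (20 mol%), AIBN (10 mol%), toluene, 90 °C
Reagents that add atoms: none
Why: Barton–McCombie deoxygenation; the secondary C3 radical is reduced by benzeneselenol (formed in the flask from the diselenide and the stannane), a hydrogen donor fast enough to outrun 5-exo cyclization onto the side-chain olefin, and no stereocentre is affected.

Step 12
Reactants: 16 methyl ester
Product: 18 (2E)-3-methyl-5-[(4aS,5S,8aS)-2,5,8a-trimethyl-5-(4-methylpent-3-en-1-yl)-3,4,4a,5,6,7,8,8a-octahydronaphthalen-1-yl]pent-2-enoic acid, via lithium carboxylate 17 (not isolated)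
Conditions: LiOH (5 equiv), THF–MeOH–H2O, 45 °C; then aq. HCl to pH 3
Reagents that add atoms: lithium hydroxide, [Li+].[OH-]
Why: saponification by acyl–oxygen cleavage of the β,β-disubstituted enoate leaves the (E)-olefin geometry and all stereocentres untouched.

## Compound list

1 | geraniol, (2E)-3,7-dimethylocta-2,6-dien-1-ol | CC(C)=CCC/C(C)=C/CO | starting material
2 | (2S,3S)-2,3-epoxygeraniol, [(2S,3S)-3-methyl-3-(4-methylpent-3-en-1-yl)oxiran-2-yl]methanol | OC[C@@H]1O[C@@]1(C)CCC=C(C)C | intermediate
3 | (2R,3S)-3-methyl-3-(4-methylpent-3-en-1-yl)oxirane-2-carbaldehyde | O=C[C@@H]1O[C@@]1(C)CCC=C(C)C | intermediate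
4 | methyl (2E,6E)-farnesoate, methyl (2E,6E)-3,7,11-trimethyldodeca-2,6,10-trienoate | CC(C)=CCC/C(C)=C/CC/C(C)=C/C(=O)OC | starting material
5 | methyl (2E,6E,10E)-12-hydroxy-3,7,11-trimethyldodeca-2,6,10-trienoate | OC/C(C)=C/CC/C(C)=C/CC/C(C)=C/C(=O)OC | intermediate
6 | methyl (2E,6E,10E)-12-bromo-3,7,11-trimethyldodeca-2,6,10-trienoate | BrC/C(C)=C/CC/C(C)=C/CC/C(C)=C/C(=O)OC | intermediate
7 | [(2E,6E,10E)-12-methoxy-2,6,10-trimethyl-12-oxododeca-2,6,10-trien-1-yl]triphenylphosphonium bromide | [Br-].c1ccccc1[P+](c1ccccc1)(c1ccccc1)C/C(C)=C/CC/C(C)=C/CC/C(C)=C/C(=O)OC | intermediate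
8 | phosphonium ylide of 7 | [CH-]([P+](c1ccccc1)(c1ccccc1)c1ccccc1)/C(C)=C/CC/C(C)=C/CC/C(C)=C/C(=O)OC | intermediate (not isolated)
9 | methyl (2E,6E,10E)-3,7,11-trimethyl-13-[(2S,3S)-3-methyl-3-(4-methylpent-3-en-1-yl)oxiran-2-yl]trideca-2,6,10,12-tetraenoate, 12E/12Z mixture | CC(C)=CCC[C@]1(C)O[C@H]1C=C/C(C)=C/CC/C(C)=C/CC/C(C)=C/C(=O)OC | intermediate
10 | methyl (2E,6E,10E)-3,7,11-trimethyl-13-[(2S,3S)-3-methyl-3-(4-methylpent-3-en-1-yl)oxiran-2-yl]trideca-2,6,10-trienoate | CC(C)=CCC[C@]1(C)O[C@H]1CC/C(C)=C/CC/C(C)=C/CC/C(C)=C/C(=O)OC | intermediate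
11 | monocyclic C10 carbocation, ring A closed, C3 oxygen bound to MeAlCl2 | CC(C)=CCC[C@]1(C)[C@@H](O[Al-](C)(Cl)Cl)CC[C+](C)[C@H]1CC/C(C)=C/CC/C(C)=C/C(=O)OC | intermediate (not isolated)
12 | bicyclic C8 carbocation, rings A and B closed, C3 oxygen bound to MeAlCl2 | CC(C)=CCC[C@]1(C)[C@@H](O[Al-](C)(Cl)Cl)CC[C@]2(C)[C@@H](CC/C(C)=C/C(=O)OC)[C+](C)CC[C@@H]12 | intermediate (not isolated)
13 | 3β-hydroxy 7-ene bicyclic methyl ester (3β-OH, 4β-CH3, 4α-(4-methylpent-3-enyl), 5α-H, 9α-H, 10β-CH3, C7=C8 olefin, (E)-enoate side chain on C9) | CC(C)=CCC[C@]1(C)[C@@H](O)CC[C@]2(C)[C@@H](CC/C(C)=C/C(=O)OC)C(C)=CC[C@@H]12 | intermediate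
14 | methyl (2E)-5-[(4aR,5S,6S,8aS)-6-hydroxy-2,5,8a-trimethyl-5-(4-methylpent-3-en-1-yl)-3,4,4a,5,6,7,8,8a-octahydronaphthalen-1-yl]-3-methylpent-2-enoate (3β-hydroxy 8-ene) | CC(C)=CCC[C@]1(C)[C@@H](O)CC[C@]2(C)C(CC/C(C)=C/C(=O)OC)=C(C)CC[C@@H]12 | intermediate
15 | O-(3β-yl) 1H-imidazole-1-carbothioate of 14 | CC(C)=CCC[C@]1(C)[C@@H](OC(=S)n3ccnc3)CC[C@]2(C)C(CC/C(C)=C/C(=O)OC)=C(C)CC[C@@H]12 | intermediate
16 | methyl (2E)-3-methyl-5-[(4aS,5S,8aS)-2,5,8a-trimethyl-5-(4-methylpent-3-en-1-yl)-3,4,4a,5,6,7,8,8a-octahydronaphthalen-1-yl]pent-2-enoate | CC(C)=CCC[C@]1(C)CCC[C@]2(C)C(CC/C(C)=C/C(=O)OC)=C(C)CC[C@@H]12 | intermediate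
17 | lithium carboxylate of 18 | [Li+].CC(C)=CCC[C@]1(C)CCC[C@]2(C)C(CC/C(C)=C/C(=O)[O-])=C(C)CC[C@@H]12 | intermediate (not isolated)
18 | (2E)-3-methyl-5-[(4aS,5S,8aS)-2,5,8a-trimethyl-5-(4-methylpent-3-en-1-yl)-3,4,4a,5,6,7,8,8a-octahydronaphthalen-1-yl]pent-2-enoic acid | CC(C)=CCC[C@]1(C)CCC[C@]2(C)C(CC/C(C)=C/C(=O)O)=C(C)CC[C@@H]12 | target

## Step count and risks

Total steps: 12. Longest linear sequence: 10 steps (steps 3–12, from 4).

Steps most likely to fail:

1. Step 8. The C10 cation may lose a proton or be captured before ring B closes (arrest after ring A), and the ester carbonyl may sequester the Lewis acid and slow epoxide activation. The fallback sets out from 10 and comes back at 13. The cascade is replaced by two separate ring closures: the monocyclic hydroxy ester F1 (ring A closed, exocyclic methylene at C10, dienoate chain on C5 intact) is isolated from the MeAlCl2 reaction. Ring B is then closed in a known stepwise cation–olefin cyclization (SnCl4, CH2Cl2, −78 °C), in which protonation of the 1,1-disubstituted olefin regenerates the C10 cation and the C8=C9 olefin captures it.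

2. Step 9. The equilibrium may stop short of full conversion to the tetrasubstituted olefin, and on long acid contact the isopropylidene olefin may leak into the isopropenyl position. The fallback sets out from 13, comes back at 14 and makes no new compound (F0). Thermodynamic funnelling of the whole batch is replaced by a separation–recycle scheme: the crude olefin mixture from step 8 is resolved on AgNO3-impregnated silica, where the tetrasubstituted 8-ene 14 is bound least. Only the recovered 7-ene and 8(17)-ene are returned to short acid pulses, so converted material is never re-exposed.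

3. Step 11. The C3 radical may close a five-membered ring (5-exo) onto the side-chain olefin before hydrogen transfer. The fallback sets out from 14 and comes back at 16 by an ionic sequence that never forms a C3 radical. Dess–Martin oxidation gives the 3-ketone F2. Tf2O with 2,6-di-tert-butyl-4-methylpyridine gives the enol triflate F3 (enolisation is possible only toward C2, C4 being quaternary). Pd(OAc)2/PPh3-catalysed reduction with HCO2H–Bu3N gives the 2-ene F4, and diimide (as in step 7) saturates this only 1,2-disubstituted olefin to 16.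

Further compounds

F1 | step 8 | monocyclic hydroxy ester: ring A closed (3β-OH, 4β-CH3, 4α-(4-methylpent-3-enyl), 5α-H), exocyclic methylene at C10, methyl (2E,6E)-dienoate chain on C5 | CC(C)=CCC[C@]1(C)[C@@H](O)CCC(=C)[C@H]1CC/C(C)=C/CC/C(C)=C/C(=O)OC
F0 | step 9 | none | none
F2 | step 11 | 3-ketone of 14 | CC(C)=CCC[C@]1(C)C(=O)CC[C@]2(C)C(CC/C(C)=C/C(=O)OC)=C(C)CC[C@@H]12
F3 | step 11 | enol triflate of F2 (C2=C3 olefin, triflate on C3) | CC(C)=CCC[C@]1(C)C(OS(=O)(=O)C(F)(F)F)=CC[C@]2(C)C(CC/C(C)=C/C(=O)OC)=C(C)CC[C@@H]12
F4 | step 11 | 2-ene analogue of 16 (C2=C3 olefin in ring A) | CC(C)=CCC[C@]1(C)C=CC[C@]2(C)C(CC/C(C)=C/C(=O)OC)=C(C)CC[C@@H]12
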